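**Strategy.** The target is disconnected across both C–O bonds of the 1,4-dioxane ring into (E)-3,3',4,5,5'-pentahydroxystilbene and a sinapoyl unit bearing a camphorsultam auxiliary. One oxidative operation joins them: the central oxygen O4 of the trihydroxyphenyl ring bonds to C8 (the carbon α to the carbonyl) of the sinapoyl radical, and the quinone methide so formed is closed at benzylic C7 by a flanking hydroxyl, giving the dioxane ring and both stereocentres. The step exploits the weak central O–H of the pyrogallol ring, the equivalence of its two flanking hydroxyls (O3, O5), and the para-hydroxyl of the dimethoxyphenyl ring, which turns C7–C8 into a radical/quinone-methide pair. Hydride removal of the auxiliary then reveals the hydroxymethyl group.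

Key step: step 6

Numbering used: C7, C8, C9 are the side-chain carbons of the sinapyl unit (C7 benzylic, C9 the carbonyl/CH2OH carbon); O3, O4, O5 are the oxygens of the trihydroxyphenyl ring of 4.

Remark (assumption on the chemistry): the facial sense of induction by (2R)-bornane-10,2-sultam at C8 is assumed from the accepted rotamer model for radicals α to N-acyl sultams; should the coupling favour the other face, the equally available (2S)-sultam is used and nothing else changes.

**Step 1**
Reactants: 1 3,4,5-trimethoxybenzaldehyde; 2 diethyl (3,5-dimethoxybenzyl)phosphonate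
Product: 3 (E)-3,3',4,5,5'-pentamethoxystilbene
Conditions: KOtBu, THF, 0 °C → rt
Reagents that add atoms: none
Why: Horner–Wadsworth–Emmons olefination, in which the benzylic phosphonate anion adds to the aldehyde and phosphate is lost from the equilibrated adduct, should give the (E)-stilbene.

**Step 2**
Reactants: 3 (E)-3,3',4,5,5'-pentamethoxystilbene
Product: 4 (E)-3,3',4,5,5'-pentahydroxystilbene
Conditions: BBr3 (excess), CH2Cl2, −78 °C → rt; then H2O
Reagents that add atoms: none
Why: BBr3 ether cleavage (boron coordinates each methoxy oxygen and bromide removes the methyl group by SN2) should free all five phenols while the (E)-alkene is left alone at low temperature.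

**Step 3**
Reactants: 5 (2R)-bornane-10,2-sultam; 6 bromoacetyl bromide
Product: 7 N-(bromoacetyl)-(2R)-bornane-10,2-sultam
Conditions: NaH, THF, 0 °C; then 6, 0 °C → rt
Reagents that add atoms: none
Why: N-acylation of the sodium sultam, where the acyl bromide carbon reacts far faster than the alkyl bromide carbon, so the bromomethyl group is kept.

**Step 4**
Reactants: 7 N-(bromoacetyl)-(2R)-bornane-10,2-sultam
Product: 9 N-[(triphenylphosphanylidene)acetyl]-(2R)-bornane-10,2-sultam (stabilised ylide), via phosphonium bromide 8 (not isolated)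
Conditions: PPh3, THF, 50 °C; then Et3N, CH2Cl2, rt
Reagents that add atoms: triphenylphosphine, c1ccc(cc1)P(c1ccccc1)c1ccccc1
Why: SN2 quaternisation of the phosphine by the α-bromo imide and deprotonation of the acidic CH2 is the standard preparation of an acyl-stabilised Wittig reagent and does not involve the sultam stereocentres.

**Step 5**
Reactants: 9 N-[(triphenylphosphanylidene)acetyl]-(2R)-bornane-10,2-sultam; 10 syringaldehyde (4-hydroxy-3,5-dimethoxybenzaldehyde)
Product: 11 N-[(E)-3-(4-hydroxy-3,5-dimethoxyphenyl)prop-2-enoyl]-(2R)-bornane-10,2-sultam (N-sinapoyl sultam)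
Conditions: toluene, 90 °C
Reagents that add atoms: none
Why: Wittig olefination with a stabilised ylide is (E)-selective through reversible oxaphosphetane formation and runs under neutral conditions that tolerate the free phenol of the aldehyde.

**Step 6**
Reactants: 4 (E)-3,3',4,5,5'-pentahydroxystilbene; 11 N-sinapoyl-(2R)-bornane-10,2-sultam
Product: 13 N-{[(2R,3S)-6-[(E)-2-(3,5-dihydroxyphenyl)ethenyl]-8-hydroxy-3-(4-hydroxy-3,5-dimethoxyphenyl)-2,3-dihydro-1,4-benzodioxin-2-yl]carbonyl}-(2R)-bornane-10,2-sultam (2,3-trans), via quinone methide ether 12 (not isolated)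
Conditions: Ag2CO3 (1.2 equiv), 11 (1.3 equiv), acetone–toluene 1:2, 25 °C, dark, N2; 4 added slowly
Reagents that add atoms: none
Why: Ag(I) oxidises both phenols by one electron, the radical of 4 couples through its central oxygen O4 with C8 of the sinapoyl radical (spin α to the acyl sultam) to give quinone methide 12, and a flanking hydroxyl adds to C7 with rearomatisation. The closest known reaction type is the Ag2CO3- or peroxidase-mediated oxidative coupling of catechols with 4-hydroxycinnamyl or 4-hydroxycinnamoyl phenols to trans-2-aryl-1,4-benzodioxanes, combined with the camphorsultam-controlled oxidative coupling known for feruloyl sultams. The dioxane ring closes by a 6-exo-trig oxa-Michael addition of the phenol to the exocyclic C7=C(ring) bond of the quinone methide. C8 (dioxane C2) is set in the radical–radical coupling by the sultam, whose preferred rotamer (C=O anti to SO2, enoyl s-cis) leaves one face of C8 open, and C7 (dioxane C3) is set by C8 through a reversible addition that places the aryl group equatorial and trans to the acyl group. The step needs cross-coupling over self-coupling and O4–C8 over O3–C8 bonding: the sinapoyl radical has both ortho positions blocked by methoxy groups and dimerises slowly, so it should intercept the pyrogallol radical that is kept dilute by slow addition, and the central oxygen has the weakest O–H bond of the triol (two hydrogen-bond donors beside it, stilbene in the para position), while either flanking hydroxyl closes to the same ring. Diastereomers from incomplete facial control differ in their relation to the auxiliary and are to be removed by chromatography or crystallisation before step 7.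

**Step 7**
Reactants: 13 N-acyl sultam of the trans-benzodioxane
Product: 14 5-[(E)-2-[(2S,3S)-8-hydroxy-3-(4-hydroxy-3,5-dimethoxyphenyl)-2-(hydroxymethyl)-2,3-dihydro-1,4-benzodioxin-6-yl]ethenyl]benzene-1,3-diol (target)
Conditions: LiBH4 (excess), THF, 0 °C → rt; aq. NH4Cl
Reagents that add atoms: none
Why: Reductive cleavage of the N-acyl sultam by borohydride (hydride addition to the imide carbonyl, loss of the sulfonamide anion, reduction of the aldehyde) should give the primary alcohol and return the auxiliary, and the two dioxane stereocentres are not touched because no enolisation is expected under these weakly basic conditions at 0 °C.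

**Compound list**

1 | 3,4,5-trimethoxybenzaldehyde | COc1cc(C=O)cc(OC)c1OC | starting material
2 | diethyl (3,5-dimethoxybenzyl)phosphonate | CCOP(=O)(Cc1cc(OC)cc(OC)c1)OCC | starting material
3 | (E)-3,3',4,5,5'-pentamethoxystilbene [(E)-1-(3,5-dimethoxyphenyl)-2-(3,4,5-trimethoxyphenyl)ethene] | COc1cc(/C=C/c2cc(OC)c(OC)c(OC)c2)cc(OC)c1 | intermediate
4 | (E)-3,3',4,5,5'-pentahydroxystilbene [5-[(E)-2-(3,5-dihydroxyphenyl)ethenyl]benzene-1,2,3-triol] | Oc1cc(O)cc(/C=C/c2cc(O)c(O)c(O)c2)c1 | intermediate
5 | (2R)-bornane-10,2-sultam [(1S,2R,4R)-2,10-camphorsultam, the (−)-enantiomer] | N1[C@@H]2C[C@H]3CC[C@]2(CS1(=O)=O)C3(C)C | starting material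
6 | bromoacetyl bromide | BrCC(Br)=O | starting material
7 | N-(bromoacetyl)-(2R)-bornane-10,2-sultam | BrCC(=O)N1[C@@H]2C[C@H]3CC[C@]2(CS1(=O)=O)C3(C)C | intermediate
8 | {2-oxo-2-[(2R)-bornane-10,2-sultam-N-yl]ethyl}triphenylphosphonium bromide | [Br-].O=C(C[P+](c1ccccc1)(c1ccccc1)c1ccccc1)N1[C@@H]2C[C@H]3CC[C@]2(CS1(=O)=O)C3(C)C | intermediate
9 | N-[(triphenylphosphanylidene)acetyl]-(2R)-bornane-10,2-sultam (stabilised ylide) | O=C(C=P(c1ccccc1)(c1ccccc1)c1ccccc1)N1[C@@H]2C[C@H]3CC[C@]2(CS1(=O)=O)C3(C)C | intermediate
10 | syringaldehyde (4-hydroxy-3,5-dimethoxybenzaldehyde) | COc1cc(C=O)cc(OC)c1O | starting material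
11 | N-[(E)-3-(4-hydroxy-3,5-dimethoxyphenyl)prop-2-enoyl]-(2R)-bornane-10,2-sultam (N-sinapoyl sultam) | COc1cc(/C=C/C(=O)N2[C@@H]3C[C@H]4CC[C@]3(CS2(=O)=O)C4(C)C)cc(OC)c1O | intermediate
12 | N-[(2R)-2-{2,6-dihydroxy-4-[(E)-2-(3,5-dihydroxyphenyl)ethenyl]phenoxy}-3-(3,5-dimethoxy-4-oxocyclohexa-2,5-dien-1-ylidene)propanoyl]-(2R)-bornane-10,2-sultam (quinone methide) | Oc1cc(O)cc(/C=C/c2cc(O)c(O[C@H](C=C3C=C(OC)C(=O)C(OC)=C3)C(=O)N3[C@@H]4C[C@H]5CC[C@]4(CS3(=O)=O)C5(C)C)c(O)c2)c1 | intermediate
13 | N-{[(2R,3S)-6-[(E)-2-(3,5-dihydroxyphenyl)ethenyl]-8-hydroxy-3-(4-hydroxy-3,5-dimethoxyphenyl)-2,3-dihydro-1,4-benzodioxin-2-yl]carbonyl}-(2R)-bornane-10,2-sultam (2,3-trans) | COc1cc([C@@H]2Oc3cc(/C=C/c4cc(O)cc(O)c4)cc(O)c3O[C@H]2C(=O)N2[C@@H]3C[C@H]4CC[C@]3(CS2(=O)=O)C4(C)C)cc(OC)c1O | intermediate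
14 | 5-[(E)-2-[(2S,3S)-8-hydroxy-3-(4-hydroxy-3,5-dimethoxyphenyl)-2-(hydroxymethyl)-2,3-dihydro-1,4-benzodioxin-6-yl]ethenyl]benzene-1,3-diol | COc1cc([C@@H]2Oc3cc(/C=C/c4cc(O)cc(O)c4)cc(O)c3O[C@H]2CO)cc(OC)c1O | target

Total step count: 7. Longest linear sequence: 5 steps (steps 3, 4, 5, 6, 7).

**Steps most likely to fail**

Step 6. The electron-rich pyrogallol stilbene may be consumed by competing oxidation pathways (self-coupling, bonding at the stilbene β-carbon, over-oxidation to hydroxy-o-quinone and benzotropolone products), and the facial bias of the sultam at C8 may be too low. The fallback sets out from 4 and drops the auxiliary. Coupling of 4 with the classical monolignol partner sinapyl alcohol F1 (Ag2CO3, acetone–toluene, rt) should give the trans-benzodioxane directly at the alcohol oxidation level as a racemate, that is 14 together with its (2R,3R)-enantiomer F2. A lipase (immobilised Candida antarctica lipase B, vinyl acetate, MTBE–acetone, 35 °C) is then expected to acylate the primary hydroxyl of one enantiomer only; by analogy with lipase discrimination of flavonolignan benzodioxanes of the same configuration this is taken to be the (2S,3S)-enantiomer, giving the primary acetate F3, which is separated from unreacted F2. Methanolysis (K2CO3, MeOH, 0 °C) of F3 comes back to the route at 14.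

Step 7. Hydride is consumed by four phenols, and the phenoxides formed may open the dioxane ring (β-elimination of the C3 aryloxide from the imide enolate, or expulsion through the syringyl phenoxide as a quinone methide), which would erase both stereocentres. The fallback sets out from 13. All four phenols are silylated (TBSCl, imidazole, DMF) to the tetrakis(tert-butyldimethylsilyl) ether F4, the acyl sultam is reduced (LiBH4, THF, −20 → 0 °C) to the silylated primary alcohol F5, and buffered desilylation (Et3N·3HF, THF, rt) comes back at 14.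

Step 5. The olefination may stall because the imide-stabilised ylide is weakly nucleophilic and is partly protonated by the acidic phenol of an electron-rich aldehyde. The fallback sets out from 5 and builds the enoyl sultam by acylation instead of olefination. Sinapic acid F6 is acetylated (Ac2O, pyridine) to O-acetylsinapic acid F7, which is converted (oxalyl chloride, cat. DMF, CH2Cl2) into O-acetylsinapoyl chloride F8. The sodium salt of 5 (NaH, toluene, 0 °C) is acylated by F8 to N-(O-acetylsinapoyl)sultam F9, and mild aminolysis of the aryl acetate (NH4OAc, aq. MeOH, rt) comes back at 11.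

**Further compounds**

F1 | step 6 | sinapyl alcohol [(E)-4-(3-hydroxyprop-1-enyl)-2,6-dimethoxyphenol] | COc1cc(/C=C/CO)cc(OC)c1O
F2 | step 6 | (2R,3R)-enantiomer of 14 | COc1cc([C@H]2Oc3cc(/C=C/c4cc(O)cc(O)c4)cc(O)c3O[C@@H]2CO)cc(OC)c1O
F3 | step 6 | primary acetate of 14 [(2S,3S)-2-(acetoxymethyl) compound] | COc1cc([C@@H]2Oc3cc(/C=C/c4cc(O)cc(O)c4)cc(O)c3O[C@H]2COC(C)=O)cc(OC)c1O
F4 | step 7 | tetrakis(tert-butyldimethylsilyl) ether of 13 (all four phenols silylated) | COc1cc([C@@H]2Oc3cc(/C=C/c4cc(O[Si](C)(C)C(C)(C)C)cc(O[Si](C)(C)C(C)(C)C)c4)cc(O[Si](C)(C)C(C)(C)C)c3O[C@H]2C(=O)N2[C@@H]3C[C@H]4CC[C@]3(CS2(=O)=O)C4(C)C)cc(OC)c1O[Si](C)(C)C(C)(C)C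
F5 | step 7 | tetrakis(tert-butyldimethylsilyl) ether of 14 (free primary alcohol) | COc1cc([C@@H]2Oc3cc(/C=C/c4cc(O[Si](C)(C)C(C)(C)C)cc(O[Si](C)(C)C(C)(C)C)c4)cc(O[Si](C)(C)C(C)(C)C)c3O[C@H]2CO)cc(OC)c1O[Si](C)(C)C(C)(C)C
F6 | step 5 | sinapic acid [(E)-3-(4-hydroxy-3,5-dimethoxyphenyl)prop-2-enoic acid] | COc1cc(/C=C/C(=O)O)cc(OC)c1O
F7 | step 5 | O-acetylsinapic acid [(E)-3-(4-acetoxy-3,5-dimethoxyphenyl)prop-2-enoic acid] | COc1cc(/C=C/C(=O)O)cc(OC)c1OC(C)=O
F8 | step 5 | O-acetylsinapoyl chloride | COc1cc(/C=C/C(=O)Cl)cc(OC)c1OC(C)=O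
F9 | step 5 | N-[(E)-3-(4-acetoxy-3,5-dimethoxyphenyl)prop-2-enoyl]-(2R)-bornane-10,2-sultam | COc1cc(/C=C/C(=O)N2[C@@H]3C[C@H]4CC[C@]3(CS2(=O)=O)C4(C)C)cc(OC)c1OC(C)=O
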